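The fifteen skeletal carbons form one unbroken farnesyl chain, C5–C4–C3–C2–C1–C11–C10–C9–C8–C7–C6, with methyls on C3 and C10 and two on C6. Cutting C5–C6, C5–C11 and C4–C10 unravels the cyclobutane (C4–C5–C11–C10) and the six- and seven-membered rings fused to it, leaving acyclic (2E,6E)-farnesyl diphosphate. A single synthase-mediated cationic cascade re-forms these three bonds and sets C4, C5, C10 and C11, giving α-longipinene. The C1 ketone and the C7 and C9 oxygens are added afterwards; C7 and C9 are told apart through a C9 ketone, not by selective acylation of a diol.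

Key step: step 3

Remark on numbering: longipinane numbering is used for all cage compounds: C1 carbonyl carbon, C2=C3 (methyl on C3), cyclobutane C4–C5–C11–C10 (C4 on C3, C11 on C1, C5 on C6, C10 on C9), gem-dimethyl C6, bridge C7–C8–C9, methyl on C10.
Remark on configuration: the cage of the target is that of α-longipinene with the (1R,2S,7R,8R) configuration in tricyclo[5.4.0.0(2,8)]undecane numbering; a synthase of this enantiomeric series is assumed and must be confirmed by chiral GC and optical rotation.
Remark on drawing: diphosphates are drawn as free acids and handled as ammonium salts.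

Step 1
Reactants: 1 (2E,6E)-farnesol
Product: 3 (2E,6E)-farnesyl chloride, via farnesyloxysulfonium chloride 2 (not isolated)
Conditions: NCS, Me2S, CH2Cl2, −40 to 0 °C
Reagents that add atoms: N-chlorosuccinimide, O=C1CCC(=O)N1Cl
Why: Corey–Kim chlorination: the alcohol is activated as alkoxysulfonium salt 2 and chloride displaces it at the primary carbon (SN2), so neither allylic transposition nor E/Z scrambling is expected.

Step 2
Reactants: 3 (2E,6E)-farnesyl chloride
Product: 4 (2E,6E)-farnesyl diphosphate
Conditions: (n-Bu4N)3HP2O7, MeCN, rt; cation-exchange resin (NH4+ form), aq NH4HCO3; cellulose chromatography, lyophilisation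
Reagents that add atoms: tris(tetrabutylammonium) hydrogen diphosphate, CCCC[N+](CCCC)(CCCC)CCCC.CCCC[N+](CCCC)(CCCC)CCCC.CCCC[N+](CCCC)(CCCC)CCCC.OP(=O)([O-])OP(=O)([O-])[O-]
Why: SN2 displacement of a primary allylic chloride by the soluble diphosphate trianion in a dipolar aprotic solvent is the standard preparation of allylic diphosphates and keeps the 2E geometry.

Step 3
Reactants: 4 (2E,6E)-farnesyl diphosphate
Product: 10 α-longipinene, via nerolidyl diphosphate 5 (not isolated), via humulyl cation 6 (not isolated), via allyl cation 7 (not isolated), via himachalyl cation 8 (not isolated), via longipinyl cation 9 (not isolated)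
Conditions: recombinant α-longipinene synthase (class 1 sesquiterpene synthase, wild type or active-site variant), MgCl2, HEPES buffer pH 7.5, DTT, pentane overlay, 30 °C
Reagents that add atoms: none
Why: Class 1 terpene-synthase catalysis: Mg2+-assisted ionisation of 4 and return of diphosphate at C3 give tertiary isomer 5, whose cisoid re-ionisation lets the distal C6=C7 alkene bond to C5 through C6 (anti-Markovnikov 1,11-closure to the eleven-membered ring of cation 6), after which a 1,3-hydride shift from C5 to C7 gives allyl cation 7. The C10=C11 alkene then attacks C5 through C11 (transannular closure, exo to that alkene and Markovnikov, which cuts the large ring into the six- and seven-membered rings of cis-fused cation 8), and the C3=C4 alkene attacks C10 through C4 (four-membered closure, exo to that alkene, giving tertiary cation 9) before a proton leaves C2. The closest known reaction is this same conversion by conifer sesquiterpene synthases that release α-longipinene beside longifolene, so the reaction type is established for this substrate. C4, C5, C10 and C11 are created from an achiral chain: their relative configuration is forced by the cage (the C1–C3 bridge and the C6–C9 bridge must leave the cyclobutane on opposite faces) and their absolute sense is set only by the fold that the active-site contour imposes. The step needs arrest at cation 9 by deprotonation at C2 instead of early proton loss from 8 or drift of 8 to longifolene-type cations; nothing in 4 secures this, so the synthase is chosen by GC and chiral-GC assay for this outcome.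

Step 4
Reactants: 10 α-longipinene
Product: 12 longipin-2-en-1-one, via 1-(tert-butylperoxy)longipin-2-ene 11 (not isolated)
Conditions: t-BuOOH (70% aq), dirhodium tetrakis(caprolactamate) Rh2(cap)4 (1 mol%), K2CO3, CH2Cl2, rt
Reagents that add atoms: tert-butyl hydroperoxide, CC(C)(C)OO
Why: Radical allylic oxidation of the kind that turns α-pinene into verbenone: tert-butylperoxyl abstracts hydrogen from C1, the only allylic methylene (the C4 bridgehead hydrogen cannot give a delocalised radical), the allyl radical is capped at its less hindered end C1 and mixed peroxide 11 collapses to the enone without touching a stereocentre.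

Step 5
Reactants: 12 longipin-2-en-1-one
Product: 13 (9R)-9-hydroxylongipin-2-en-1-one
Conditions: purified P450 BM3 (CYP102A1) variant selected from a mutant library for oxidation at C9, NADP+ (cat.), D-glucose, glucose dehydrogenase, catalase, phosphate buffer pH 8.0, 2-hydroxypropyl-β-cyclodextrin, air, 25 °C
Reagents that add atoms: dioxygen, O=O
Why: Proposed new method: the ferryl-oxo porphyrin radical cation of the haem abstracts a hydrogen atom from the unactivated C9 methylene and returns hydroxyl by rebound, the site being dictated only by how the variant's pocket seats the rigid enone (carbonyl held near the channel entrance, lower bridge over the iron); no enzyme is known for this position, so the variant has to be found by screening and evolving a library, the closest known reaction type being hydroxylation of unactivated ring methylenes of sesquiterpenoid ketones and lactones by engineered P450 BM3 variants; only site selectivity for C9 is demanded, because the 9-epimer and the over-oxidised ketone 14 converge in step 6.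

Step 6
Reactants: 13 (9R)-9-hydroxylongipin-2-en-1-one
Product: 15 longipina-2,7-diene-1,9-dione, via longipin-2-ene-1,9-dione 14 (not isolated)
Conditions: IBX (4 equiv), DMSO/fluorobenzene 1:2, 25 then 75 °C
Reagents that add atoms: none
Why: IBX first oxidises the secondary alcohol and then dehydrogenates the ketone through its enol; the C9 ketone can enolise only toward C8 (C10 is quaternary) and the C1 enone cannot react (C11 is a bridgehead), so only the C7=C8 bond can form, and the C9 stereocentre is erased on purpose.

Step 7
Reactants: 15 longipina-2,7-diene-1,9-dione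
Product: 17 (7R)-7-hydroxylongipin-2-ene-1,9-dione, via 7-boryl dione 16 (not isolated)
Conditions: B2pin2, CuCl (5 mol%), NaOt-Bu (10 mol%), (R)-1-[(Sp)-2-(diphenylphosphino)ferrocenyl]ethyldicyclohexylphosphine (a Josiphos ligand) or its enantiomer (6 mol%), MeOH, THF, 0 °C; then NaBO3·4H2O, THF/H2O, rt
Reagents that add atoms: sodium perborate, [Na+].[O-]OB=O
Why: Copper-catalysed asymmetric conjugate borylation followed by stereoretentive oxidation of the C–B bond; the boryl-copper species should add to the β-monosubstituted C7=C8 enone and not to the β,β-disubstituted caged C2=C3 enone, and because the lower bridge is nearly mirror-symmetric about the plane through C5, C8 and C10 the substrate has little facial bias, so the ligand antipode sets C7 (both are to be run and the one that borylates the C7 face on the C4 side is kept).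

Step 8
Reactants: 17 (7R)-7-hydroxylongipin-2-ene-1,9-dione; 18 3-methylbut-2-enal
Product: 20 (7R,9R)-9-hydroxy-7-(3-methylbut-2-enoyloxy)longipin-2-en-1-one, via C7 hemiacetal 19 (not isolated)
Conditions: SmI2 (0.3 equiv, premixed with 18), 18 (6 equiv), THF, −10 °C, dark
Reagents that add atoms: none
Why: Evans–Tishchenko reduction: the C7 hydroxyl adds to the aldehyde and the samarium-bound hemiacetal 19 passes its hydride to the C9 carbonyl through a six-membered transition state, so hydride enters C9 from the side of O7 and the new hydroxyl ends trans to it (anti-1,3), while the oxidised aldehyde stays on O7 as the 3-methylbut-2-enoate; one operation sets C9 and tells the two oxygens apart.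

Step 9
Reactants: 20 (7R,9R)-9-hydroxy-7-(3-methylbut-2-enoyloxy)longipin-2-en-1-one; 21 angelic acid
Product: 23 (7R,9R)-9-angeloyloxy-7-(3-methylbut-2-enoyloxy)longipin-2-en-1-one (target), via angelic mixed anhydride 22 (not isolated)
Conditions: 21, 2,4,6-trichlorobenzoyl chloride, Et3N, toluene, rt; then 20, toluene, 80 °C
Reagents that add atoms: none
Why: Yamaguchi esterification run without DMAP: the alcohol attacks the angeloyl carbonyl of 22 because the other carbonyl is blocked by two ortho chlorines, and these conditions are known to acylate hindered secondary alcohols with angelic acid without Z-to-E isomerisation to the tiglate; C9 keeps its configuration because its C–O bond is not broken.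

Compound list

1 | (2E,6E)-farnesol | CC(C)=CCC/C(C)=C/CC/C(C)=C/CO | starting material
2 | (2E,6E)-farnesyloxy(dimethyl)sulfonium chloride | CC(C)=CCC/C(C)=C/CC/C(C)=C/CO[S+](C)C.[Cl-] | intermediate (not isolated)
3 | (2E,6E)-farnesyl chloride | CC(C)=CCC/C(C)=C/CC/C(C)=C/CCl | intermediate
4 | (2E,6E)-farnesyl diphosphate (drawn as the free acid; isolated and used as its ammonium salt) | CC(C)=CCC/C(C)=C/CC/C(C)=C/COP(=O)(O)OP(=O)(O)O | intermediate
5 | (6E)-nerolidyl diphosphate, enzyme-bound (configuration at the carbinol carbon fixed by the enzyme, not specified) | CC(C)=CCC/C(C)=C/CCC(C)(C=C)OP(=O)(O)OP(=O)(O)O | intermediate (not isolated)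
6 | (Z,E)-humulyl cation, eleven-membered ring, cation at C7 | C1/C=C(C)\CC/C=C(C)/CC[CH+]C1(C)C | intermediate (not isolated)
7 | allyl cation C5–C4–C3 of the eleven-membered ring (after the 1,3-hydride shift) | [CH+]1/C=C(C)\CC/C=C(C)/CCCC1(C)C | intermediate (not isolated)
8 | cis-fused himachalyl cation, cation at C10 | C1CCC(C)(C)[C@H]2C=C(C)CC[C@H]2[C+]1C | intermediate (not isolated)
9 | longipinyl cation, cation at C3 | C1CCC(C)(C)[C@@H]2[C@H]3CC[C+](C)[C@@H]2[C@]31C | intermediate (not isolated)
10 | α-longipinene, (4R,5R,10S,11R) in longipinane numbering, the same as (1R,2S,7R,8R)-2,6,6,9-tetramethyltricyclo[5.4.0.0(2,8)]undec-9-ene | C1CCC(C)(C)[C@@H]2[C@H]3CC=C(C)[C@@H]2[C@]31C | intermediate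
11 | 1-(tert-butylperoxy)longipin-2-ene (C1 epimers, cage as in 10) | C1CCC(C)(C)[C@@H]2[C@H]3C(OOC(C)(C)C)C=C(C)[C@@H]2[C@]31C | intermediate (not isolated)
12 | (4R,5S,10R,11R)-longipin-2-en-1-one | C1CCC(C)(C)[C@@H]2[C@H]3C(=O)C=C(C)[C@@H]2[C@]31C | intermediate
13 | (4R,5S,9R,10R,11R)-9-hydroxylongipin-2-en-1-one (hydroxyl on the C11 side of the lower bridge) | O[C@@H]1CCC(C)(C)[C@@H]2[C@H]3C(=O)C=C(C)[C@@H]2[C@]31C | intermediate
14 | (4R,5S,10R,11R)-longipin-2-ene-1,9-dione | O=C1CCC(C)(C)[C@@H]2[C@H]3C(=O)C=C(C)[C@@H]2[C@]31C | intermediate (not isolated)
15 | (4R,5S,10R,11R)-longipina-2,7-diene-1,9-dione | O=C1C=CC(C)(C)[C@@H]2[C@H]3C(=O)C=C(C)[C@@H]2[C@]31C | intermediate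
16 | (4R,5S,7R,10R,11R)-7-(4,4,5,5-tetramethyl-1,3,2-dioxaborolan-2-yl)longipin-2-ene-1,9-dione | O=C1C[C@@H](B2OC(C)(C)C(C)(C)O2)C(C)(C)[C@@H]3[C@H]4C(=O)C=C(C)[C@@H]3[C@]41C | intermediate (not isolated)
17 | (4R,5S,7R,10R,11R)-7-hydroxylongipin-2-ene-1,9-dione (hydroxyl on the C4 side of the lower bridge) | O=C1C[C@@H](O)C(C)(C)[C@@H]2[C@H]3C(=O)C=C(C)[C@@H]2[C@]31C | intermediate
18 | 3-methylbut-2-enal | CC(C)=CC=O | starting material
19 | hemiacetal of 17 at O7 with 18 (samarium-bound; hemiacetal carbon unspecified) | O=C1C[C@@H](OC(O)C=C(C)C)C(C)(C)[C@@H]2[C@H]3C(=O)C=C(C)[C@@H]2[C@]31C | intermediate (not isolated)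
20 | (4R,5S,7R,9R,10R,11R)-9-hydroxy-7-(3-methylbut-2-enoyloxy)longipin-2-en-1-one | O[C@@H]1C[C@@H](OC(=O)C=C(C)C)C(C)(C)[C@@H]2[C@H]3C(=O)C=C(C)[C@@H]2[C@]31C | intermediate
21 | angelic acid, (Z)-2-methylbut-2-enoic acid | C/C=C(/C)C(=O)O | starting material
22 | (Z)-2-methylbut-2-enoic 2,4,6-trichlorobenzoic anhydride | C/C=C(/C)C(=O)OC(=O)c1c(Cl)cc(Cl)cc1Cl | intermediate (not isolated)
23 | (4R,5S,7R,9R,10R,11R)-9-[(Z)-2-methylbut-2-enoyloxy]-7-(3-methylbut-2-enoyloxy)longipin-2-en-1-one, CNP0277258.2 | C/C=C(/C)C(=O)O[C@@H]1C[C@@H](OC(=O)C=C(C)C)C(C)(C)[C@@H]2[C@H]3C(=O)C=C(C)[C@@H]2[C@]31C | target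

Total step count: 9. Longest linear sequence: 9 steps (1 to 23); 18 and 21 enter as purchased.

Steps most likely to fail

Step 5. No library variant may seat C9 over the haem: oxidation could go to the more exposed C8 methylene, to C7 or to the C3 methyl, or turnover on this compact cage may stay too low to be preparative. The fallback uses known chemistry, sets out from 12 and returns at 15.
- Visible-light C–H bromination of 12 with N-bromo-N-tert-butyl-3,5-bis(trifluoromethyl)benzamide in benzene should take C8, the only ring methylene not flanked by a quaternary carbon and the one farthest from the electron-poor enone (the bulky, electrophilic amidyl radical is the hydrogen abstractor). This gives 8-bromolongipin-2-en-1-one F1.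
- DBU in toluene at 100 °C (E2) should give longipina-2,7-dien-1-one F2 together with longipina-2,8-dien-1-one F3. The pair need not be separated, since both lose an allylic hydrogen to the same C7–C8–C9 allyl radical.
- Allylic oxidation under the conditions of step 4 then gives 15 and its regioisomer longipina-2,8-diene-1,7-dione F4, which are separated by chromatography.
- The cost is the uncontrolled site of oxygen capture, which may divert up to half of the material into F4, and possible competing bromination at the C3 methyl.

Step 3. The cascade may leave the desired channel: early proton loss from 8, diversion of 8 to longifolene-type cations, formation of the opposite antipode, or slow turnover through product inhibition. The fallback takes the cage from the chiral pool instead of building it; it sets out from purchased 10 and returns at 10. α-Longipinene is an article of commerce isolated from conifer oleoresin. Provided chiral GC and the sign of rotation confirm the (1R,2S,7R,8R) series, it enters at step 4 and steps 1 to 3 fall away. No new compound arises.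

Step 8. Hydride transfer within the samarium-bound hemiacetal may be slow at the hindered C9 carbonyl, so that retro-aldol ring opening, dehydration back to 15 or 1,3-acyl migration compete. The fallback sets out from 17 and returns at 20.
- Saksena–Evans reduction of 17 with Me4NBH(OAc)3 in MeCN/AcOH at −30 °C delivers hydride from the boron bound to O7 to the same face of C9 and should give the trans-diol (7R,9R)-7,9-dihydroxylongipin-2-en-1-one F5.
- Acylation of F5 with one equivalent of 3-methylbut-2-enoyl chloride and pyridine in CH2Cl2 at −20 °C gives 20 after chromatography.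
- The two hydroxyls are similarly hindered, so regiocontrol cannot be taken for granted; material acylated elsewhere is returned to F5 by methanolysis with K2CO3.

Further compounds

F1 | step 5 | 8-bromolongipin-2-en-1-one (C8 epimers) | C1C(Br)CC(C)(C)[C@@H]2[C@H]3C(=O)C=C(C)[C@@H]2[C@]31C
F2 | step 5 | longipina-2,7-dien-1-one | C1C=CC(C)(C)[C@@H]2[C@H]3C(=O)C=C(C)[C@@H]2[C@]31C
F3 | step 5 | longipina-2,8-dien-1-one | C1=CCC(C)(C)[C@@H]2[C@H]3C(=O)C=C(C)[C@@H]2[C@]31C
F4 | step 5 | longipina-2,8-diene-1,7-dione | C1=CC(=O)C(C)(C)[C@@H]2[C@H]3C(=O)C=C(C)[C@@H]2[C@]31C
F0 | step 3 | none | none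
F5 | step 8 | (7R,9R)-7,9-dihydroxylongipin-2-en-1-one | O[C@@H]1C[C@@H](O)C(C)(C)[C@@H]2[C@H]3C(=O)C=C(C)[C@@H]2[C@]31C
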